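At the time of reading, 25 min for Wednesday's flask and 50 min for Tuesday's, you want to know which species holds most of the starting material, and how much. The two flasks have the same charges, so Tuesday's is Wednesday's left standing longer.

| flask | starting material | reagent | remark | time |
|---|---|---|---|---|
| gamma | 0.034 M | 0.050 M | run made earlier |  |
| epsilon | 0.075 M | 0.050 M | run made earlier |  |
| zeta | 0.050 M | 0.10 M | run made earlier |  |
| Tuesday's | 0.050 M | 0.0500 M |  | 50 min |
| Wednesday's | 0.050 M | 0.0500 M |  | 25 min |

| run | time / min | triple product / % | starting material / % | single product / % | bis adduct / % |
|---|---|---|---|---|---|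
| gamma | 2.00 | 0 | 92 | 6 | 0 |
| gamma | 5.00 | 0 | 88 | 16 | 0 |
| gamma | 10.0 | 1 | 73 | 24 | 2 |
| gamma | 25.0 | 3 | 53 | 40 | 6 |
| epsilon | 3.00 | 3 | 89 | 10 | 1 |
| epsilon | 8.00 | 0 | 82 | 21 | 1 |
| epsilon | 15.0 | 0 | 70 | 27 | 5 |
| epsilon | 25.0 | 0 | 64 | 33 | 4 |
| zeta | 2.00 | 1 | 85 | 13 | 0 |
| zeta | 5.00 | 0 | 71 | 24 | 2 |
| zeta | 10.0 | 1 | 55 | 39 | 6 |
| zeta | 25.0 | 0 | 28 | 52 | 16 |

(each reading ± 1.5 percentage points)

- which of these there is most of at the end, counted by the starting material in it, Tuesday's (single product / triple product / starting material / bis adduct)
- which of these there is most of at the end, counted by the starting material in it, Wednesday's (single product / triple product / starting material / bis adduct)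
- amount of the one of these that there is most of at the end, in percent of the starting material charged, Tuesday's
- amount of the one of these that there is most of at the end, in percent of the starting material charged, Wednesday's



The first way to Wednesday's starting material uses no scheme. The gamma and epsilon runs have the same c(reagent) as Wednesday's flask, and their c(starting material) lies on either side of it. At 25.0 min they read 53% and 64%, so a straight line between them gives 57.3%.

The second way uses the zeta run. It reads 0.645 L mol⁻¹ min⁻¹ for κ, the pair constant: the logarithm of charged over remaining starting material, divided by time and by mean c(reagent). That mean lies between the charge and the charge less what the products hold, with one reagent in single product and two in bis adduct. Zeta also reads 1.24 reagent taken per starting material consumed.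

Each round treats the reaction as pseudo-first-order at a fixed c(reagent). Holding the charge gives 44.7% left on Wednesday's, but this round cheats, since reagent is consumed. Putting the mean back gives 58.8%, and once more gives 54.8%. A further round gives 55.9%, which is still 1.1 percentage points away from the round before. This last value lies 1.4 points from the straight line, beside a scatter of 1.5 points, so the two ways agree roughly.

For Tuesday's, continue from 55.9% with 0.0228 M of reagent. Holding that gives 38.7%, and the mean gives 42.2%. With triple product taken as nil, single product comes to 44.2%, more than the starting material.

The forecast gives starting material at 58% (54% to 62%) on Wednesday's and single product at 48% (44% to 52%) on Tuesday's, from a constant of about 0.6 per molar per minute: “So SM still leads on Wednesday, while single product overtakes it on Tuesday.” Both its amounts stand above the reckoning here.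

Wednesday's flask gives starting material at 56.8%, and Tuesday's gives single product at 47.2%.

    reagent + triple product → tetra adduct (k = 0.0666 L mol⁻¹ s⁻¹)
    reagent ⇌ dormant form (K = 2.76, k = 0.0796 s⁻¹)
    reagent + bis adduct → triple product (k = 0.00123 L mol⁻¹ s⁻¹)
    reagent + single product → bis adduct (k = 0.0171 L mol⁻¹ s⁻¹)
    starting material + reagent → single product (k = 0.0393 L mol⁻¹ s⁻¹)

Wednesday's flask holds 13.5% of its reagent free, beside 0.0189 M of dormant form. Its own amounts put κ at 0.598 L mol⁻¹ min⁻¹. On the neighbour flask with 0.12 M of reagent, where single product stands at 52.6% and bis adduct at 22.8%, this κ gives 24.0%, and that flask holds 24.2% of starting material.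

The earlier runs and the new flask are calculated with made-up constants; scatter was added.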